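We start from a small charge, ash with 10 mM of solid Q, and follow [X.L] at the end as the charge is raised to 50 mM in birch.

    Q ⇌ X, rate k1*(cs1 - [X]) while solid is left; crystals form when [X] > cs1 (cs1 = 4.5 mM, k1 = 0.28 min⁻¹)
    X + L → X.L (k2 = 700 M⁻¹ min⁻¹)
    D ⇌ L, rate k3*(csat - [L]) (k3 = 10 min⁻¹, csat = 0.54 mM)
    2 Q → Q2 (k4 = 52 M⁻¹ min⁻¹)

| setting | ash | oak | larch | cedar | birch |
|---|---|---|---|---|---|
| Q | 10 mM | 15 mM | 25 mM | 30 mM | 50 mM |
| D | 0.54 mM (held) | 0.54 mM (held) | 0.54 mM (held) | 0.54 mM (held) | 0.54 mM (held) |
| time | 50 min | 50 min | 50 min | 50 min | 50 min |

- percentages count the Q that a species holds: one Q2 counts as two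
- for a step with 2 of a species take k times the square, and two of it per event
- solid, in amounts per volume of the solution: Q
- at the start none of L is dissolved
- at the start none of Q is in solution
- "hardly changes" means that all values lie within two and a half points (for a concentration: within two and a half percent of the largest)
- run time (ash): 50 min

* [X.L] at the end for ash, oak, larch, cedar, birch, in this order
* how that number moves from the first to the last of them (hardly changes / rises all the way / falls, then rises / rises, then falls / falls all the way)

1. First instants. With [L] at saturation, X + L → X.L is pseudo-first-order in X, with constant 0.378 min⁻¹. As an approximation we hold [L] at 0.54 mM and reckon with X. While [X] is near zero, the solid feeds X at 1.26 mM min⁻¹. In ash, Q goes to Q2 faster than that, at 10.4 mM min⁻¹.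

2. Middle. [X] climbs over about 1.52 min towards 1.91 mM, where dissolution equals consumption, and the feed falls to 0.724 mM min⁻¹. While [X] stands near that value, L is lost with constant 1.34 min⁻¹, and transfer against this loss puts [L] near 0.476 mM, lower than the 0.54 mM we hold. We accept that error and reckon with the mean of the two feeds, 0.992 mM min⁻¹. The solid now loses by the square law, with coefficient 104 M⁻¹ min⁻¹, and by this feed. The two losses are equal at the crossover charge, the square root of feed over coefficient, 3.09 mM. Each flask starts above it.

3. End. Integrating this balance down to zero solid, the amount dissolved is the crossover charge times the arctangent of charge over crossover charge. Above the crossover, that is a ceiling of 4.85 mM minus a shortfall, the crossover charge squared over the charge. Dividing the amount dissolved by the feed, the solid feeds X for about 3.93 min in ash and 4.70 min in birch. Afterwards X drains with a time of 2.65 min, shorter than the 50 min of the run, so we count what dissolved as [X.L].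

4. Our row. Ceiling minus shortfall gives 3.90 mM for ash, 4.22 mM for oak, 4.47 mM for larch, 4.54 mM for cedar and 4.66 mM for birch. The shortfall shrinks with each larger charge, so our row rises all the way.

5. The forecast gave 3.9 mM for ash and 4.6 mM for birch, and said the value rises all the way, on the ground that “More starting solid only lengthens the solid's life slightly”.

6. The simulation gives 3.95 mM, 4.22 mM, 4.44 mM, 4.49 mM and 4.60 mM; the value rises all the way. In birch at 50.0 min, Q2 holds 90.8% of the Q charged. Taking the shortfall against the logarithm of the charge, the local order is the crossover charge squared over charge times [X.L]. That gives 0.0859 for larch, where the reading is 0.074, and 0.0708 for cedar, where the reading is 0.061.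

The constants are invented; the result is computed.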